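**Retrosynthetic overview**
- The prenyl group at the quaternary carbon is traced back to an allyl group (cross-metathesis, last step); allyl is an oxidation-inert stand-in that leaves the inner geranyl alkene as the only trisubstituted alkene next to the enol.
- The dihydrofuran O–C bond, together with the ring CH and carbinol stereocentres, is disconnected to the ring enol oxygen plus a (2S,3S)-epoxide of the inner geranyl alkene (ligand-controlled, enol-directed epoxidation, then 5-exo opening with inversion).
- The quaternary stereocentre comes from a Pd-catalysed asymmetric allylic alkylation of a C-geranyl acylfilicinic acid.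
- That acid comes from phloroglucinol and (R)-2-methylbutanoic acid by Friedel–Crafts acylation, gem-dimethylation and C-geranylation.
- Ring order: the carbocycle is the phloroglucinol ring throughout (dearomatised in two stages); the dihydrofuran is the only ring made, in the second-to-last step.

Assumption: (R)-2-methylbutanoic acid is bought in high ee, and each triketone is drawn and named as one of its freely interconverting enol tautomers.

**Step 1**
Reactants: 1 phloroglucinol; 2 (2R)-2-methylbutanoic acid
Product: 4 (2R)-2-methyl-1-(2,4,6-trihydroxyphenyl)butan-1-one, via acid chloride 3 (not isolated)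
Conditions: 2, (COCl)2 (1.1 equiv), cat. DMF, CH2Cl2, 0 °C to rt; then 1, AlCl3 (3.5 equiv), PhNO2, 0 °C to rt; aq. HCl work-up
Reagents that add atoms: none
Why: Friedel–Crafts acylation of an arene whose three ring CH positions are equivalent gives a single mono-ketone (deactivated towards a second acylation), and the α-stereocentre is carried through because no base is present and the temperature stays at or below rt.

**Step 2**
Reactants: 4 (2R)-2-methyl-1-(2,4,6-trihydroxyphenyl)butan-1-one
Product: 5 3,5-dihydroxy-4,4-dimethyl-2-[(2R)-2-methylbutanoyl]cyclohexa-2,5-dien-1-one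
Conditions: MeI (2.2 equiv), NaOMe (3 equiv), MeOH, 0 °C to rt
Reagents that add atoms: iodomethane, CI
Why: Dearomative double C-methylation (enolate alkylation) in methanol, where hydrogen bonding to the oxygens steers iodomethane to carbon and the second methyl enters the already methylated carbon to give the gem-dimethyl ring as the main product (separated from mono- and over-methylated material), the sec-butyl stereocentre being untouched because only the far more acidic ring enols are deprotonated.

**Step 3**
Reactants: 5 3,5-dihydroxy-4,4-dimethyl-2-[(2R)-2-methylbutanoyl]cyclohexa-2,5-dien-1-one; 6 geranyl bromide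
Product: 7 6-[(2E)-3,7-dimethylocta-2,6-dien-1-yl]-3,5-dihydroxy-4,4-dimethyl-2-[(2R)-2-methylbutanoyl]cyclohexa-2,5-dien-1-one
Conditions: 6 (1.0 equiv), 10% aq. KOH, 0 °C
Reagents that add atoms: none
Why: SN2 C-alkylation of the enolate at the one remaining ring CH by an allylic bromide (aqueous base favours C- over O-alkylation, one equivalent limits double alkylation) proceeds without allylic transposition so the (E)-alkene is kept, and no stereocentre is formed because the product re-enolises.

**Step 4**
Reactants: 7 6-[(2E)-3,7-dimethylocta-2,6-dien-1-yl]-3,5-dihydroxy-4,4-dimethyl-2-[(2R)-2-methylbutanoyl]cyclohexa-2,5-dien-1-one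
Product: 8 (4S)-4-[(2E)-3,7-dimethylocta-2,6-dien-1-yl]-3-hydroxy-6,6-dimethyl-2-[(2R)-2-methylbutanoyl]-4-(prop-2-en-1-yl)cyclohex-2-ene-1,5-dione
Conditions: allyl methyl carbonate (1.2 equiv), Pd2(dba)3·CHCl3 (2.5 mol %), DACH-phenyl Trost ligand (7.5 mol %, the enantiomer that delivers the (4S)-centre), CH2Cl2, 0 °C
Reagents that add atoms: allyl methyl carbonate, C=CCOC(=O)OC
Why: Tsuji–Trost asymmetric allylic alkylation: the soft triketone enolate (formed by the methoxide released from the carbonate) attacks the π-allyl palladium complex at the geranyl-bearing carbon, O-allylation being reversible under zerovalent palladium, and the chiral ligand pocket distinguishes the two enolate faces, whose flanks differ strongly (CMe2/ketone side versus chelated acyl-enol side), setting the quaternary centre as (4S).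

**Step 5**
Reactants: 8 (4S)-4-[(2E)-3,7-dimethylocta-2,6-dien-1-yl]-3-hydroxy-6,6-dimethyl-2-[(2R)-2-methylbutanoyl]-4-(prop-2-en-1-yl)cyclohex-2-ene-1,5-dione
Product: 10 (2R,3aS)-2-[(2S)-2-hydroxy-6-methylhept-5-en-2-yl]-5,5-dimethyl-7-[(2R)-2-methylbutanoyl]-3a-(prop-2-en-1-yl)-3,3a-dihydro-1-benzofuran-4,6(2H,5H)-dione, via epoxide 9 (not isolated)
Conditions: VO(OiPr)3 (5 mol %), (R,R)-N,N'-dihydroxy-N,N'-bis(diphenylacetyl)cyclohexane-1,2-diamine (7.5 mol %), t-BuOOH (1.05 equiv, decane solution), toluene, 0 °C to rt; then Et3N, rt
Reagents that add atoms: tert-butyl hydroperoxide, CC(C)(C)OO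
Why: Proposed new method: an enol-directed, ligand-controlled vanadium epoxidation with in situ cycloetherification, in which the acidic C3 enol (pKa about 5) replaces an isopropoxide on the pentavalent vanadium centre held by the C2-symmetric bishydroxamate, the η2-bound tert-butylperoxide can reach only the inner geranyl alkene (bishomoallylic to the bound oxygen; the allyl alkene is monosubstituted and far less nucleophilic, the outer alkene is out of reach), the ligand selects the alkene face to give the (2S,3S)-epoxide 9, and the enolate oxygen then opens it at the secondary carbon in a 5-exo-tet SN2 step with inversion (ring CH becomes R) while the tertiary C–O bond is untouched (carbinol S), only the C3 oxygen being able to close because the C5 ketone has no enol form; the closest known reaction type is the vanadium/tert-butyl hydroperoxide epoxidation–cyclisation of bishomoallylic alcohols to 2-(1-hydroxyalkyl)tetrahydrofurans (linalool to furanoid linalool oxides) combined with bishydroxamic-acid/vanadium asymmetric epoxidation of allylic and homoallylic alcohols, neither of which has been shown with an enol as the directing group.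

**Step 6**
Reactants: 10 (2R,3aS)-2-[(2S)-2-hydroxy-6-methylhept-5-en-2-yl]-5,5-dimethyl-7-[(2R)-2-methylbutanoyl]-3a-(prop-2-en-1-yl)-3,3a-dihydro-1-benzofuran-4,6(2H,5H)-dione
Product: 11 (2R,3aS)-2-[(2S)-2-hydroxy-6-methylhept-5-en-2-yl]-5,5-dimethyl-7-[(2R)-2-methylbutanoyl]-3a-(3-methylbut-2-en-1-yl)-3,3a-dihydro-1-benzofuran-4,6(2H,5H)-dione
Conditions: 2-methylbut-2-ene (large excess), second-generation Grubbs catalyst (5 mol %), CH2Cl2, 40 °C
Reagents that add atoms: 2-methylbut-2-ene, CC=C(C)C
Why: Olefin cross-metathesis exchanges the monosubstituted allyl alkene with the isopropylidene unit of 2-methylbut-2-ene to give the prenyl group, while the trisubstituted side-chain alkene can only exchange degenerately, the tetrasubstituted enol ether is inert and no stereocentre is touched.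

**Compound list**
1 | phloroglucinol (benzene-1,3,5-triol) | Oc1cc(O)cc(O)c1 | starting material
2 | (2R)-2-methylbutanoic acid | CC[C@@H](C)C(=O)O | starting material
3 | (2R)-2-methylbutanoyl chloride | CC[C@@H](C)C(=O)Cl | intermediate
4 | (2R)-2-methyl-1-(2,4,6-trihydroxyphenyl)butan-1-one | CC[C@@H](C)C(=O)c1c(O)cc(O)cc1O | intermediate
5 | 3,5-dihydroxy-4,4-dimethyl-2-[(2R)-2-methylbutanoyl]cyclohexa-2,5-dien-1-one | CC[C@@H](C)C(=O)C1=C(O)C(C)(C)C(O)=CC1=O | intermediate
6 | geranyl bromide [(2E)-1-bromo-3,7-dimethylocta-2,6-diene] | BrC/C=C(\C)CCC=C(C)C | starting material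
7 | 6-[(2E)-3,7-dimethylocta-2,6-dien-1-yl]-3,5-dihydroxy-4,4-dimethyl-2-[(2R)-2-methylbutanoyl]cyclohexa-2,5-dien-1-one | CC[C@@H](C)C(=O)C1=C(O)C(C)(C)C(O)=C(C/C=C(\C)CCC=C(C)C)C1=O | intermediate
8 | (4S)-4-[(2E)-3,7-dimethylocta-2,6-dien-1-yl]-3-hydroxy-6,6-dimethyl-2-[(2R)-2-methylbutanoyl]-4-(prop-2-en-1-yl)cyclohex-2-ene-1,5-dione | CC[C@@H](C)C(=O)C1=C(O)[C@](CC=C)(C/C=C(\C)CCC=C(C)C)C(=O)C(C)(C)C1=O | intermediate
9 | (4S)-3-hydroxy-6,6-dimethyl-2-[(2R)-2-methylbutanoyl]-4-{[(2S,3S)-3-methyl-3-(4-methylpent-3-en-1-yl)oxiran-2-yl]methyl}-4-(prop-2-en-1-yl)cyclohex-2-ene-1,5-dione | CC[C@@H](C)C(=O)C1=C(O)[C@](CC=C)(C[C@@H]2O[C@@]2(C)CCC=C(C)C)C(=O)C(C)(C)C1=O | intermediate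
10 | (2R,3aS)-2-[(2S)-2-hydroxy-6-methylhept-5-en-2-yl]-5,5-dimethyl-7-[(2R)-2-methylbutanoyl]-3a-(prop-2-en-1-yl)-3,3a-dihydro-1-benzofuran-4,6(2H,5H)-dione | CC[C@@H](C)C(=O)C1=C2O[C@@H]([C@@](C)(O)CCC=C(C)C)C[C@]2(CC=C)C(=O)C(C)(C)C1=O | intermediate
11 | (2R,3aS)-2-[(2S)-2-hydroxy-6-methylhept-5-en-2-yl]-5,5-dimethyl-7-[(2R)-2-methylbutanoyl]-3a-(3-methylbut-2-en-1-yl)-3,3a-dihydro-1-benzofuran-4,6(2H,5H)-dione | CC[C@@H](C)C(=O)C1=C2O[C@@H]([C@@](C)(O)CCC=C(C)C)C[C@]2(CC=C(C)C)C(=O)C(C)(C)C1=O | target

**Totals**
Total step count: 6. Longest linear sequence: 6 (from phloroglucinol).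

**Steps most likely to fail, with fallbacks**

The most exposed step is step 5, the proposed new step. The risks are:
- the triketone may chelate vanadium without directing the oxidant;
- the acyl-bearing enol carbon may be hydroxylated;
- the new tertiary alcohol of 10, itself bishomoallylic to the outer alkene, may direct a second epoxidation (hence only 1.05 equiv of oxidant);
- the facial sense of the (R,R)-ligand is a prediction, and if the first run shows the opposite sense the (S,S)-ligand is used.

The fallback uses known chemistry; it sets out from 8 and comes back at 10. Compound 8 is epoxidised without a metal by mCPBA (1.0 equiv, NaHCO3, CH2Cl2, −20 °C), a hydrogen-bond-directed peracid epoxidation next to an enol of the kind known for prenylated enolised β-dicarbonyls, and Et3N then completes the 5-exo closure. Both alkene faces react, so besides epoxide 9 the diastereomeric (2R,3R)-epoxide F1 is formed. Epoxide 9 closes to 10 and F1 closes to the (2S)-configured dihydrofuran with an (R)-carbinol F2. Compound 10 (allyl and side chain cis) and F2 (trans) are separated on silica. The conversion is kept low and 8 is recycled to limit attack on the outer alkene. Compound 10 then enters step 6.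

The second is step 4. The enantioselectivity of the Pd-catalysed alkylation on this flat, highly stabilised enolate is not established, and the sense of the ligand has to be confirmed. The fallback sets out from 7 and comes back at 8. Compound 7 is C-allylated with allyl bromide in 10% aq. KOH at 0 °C, as in step 3, which gives 8 together with its (4R)-epimer F3 in about equal amounts. The two are diastereomers because of the (R)-acyl centre and are separated by preparative HPLC on a chiral stationary phase. Compound 8 then enters step 5.

The third is step 1. The Lewis acid may enolise the aryl ketone and erode the α-stereocentre. The fallback sets out from 1 and 2 and comes back at 4. Steglich esterification (DCC, cat. DMAP, THF, 0 °C, with 1 in three-fold excess) gives the mono-ester 3,5-dihydroxyphenyl (2R)-2-methylbutanoate F4. A photo-Fries rearrangement (254 nm, MeCN, rt) then moves the acyl group to a ring carbon inside the solvent cage without acid or base. Since all ring positions are equivalent, only 4 can form.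

**Further compounds**
F1 | step 5 | (4S)-3-hydroxy-6,6-dimethyl-2-[(2R)-2-methylbutanoyl]-4-{[(2R,3R)-3-methyl-3-(4-methylpent-3-en-1-yl)oxiran-2-yl]methyl}-4-(prop-2-en-1-yl)cyclohex-2-ene-1,5-dione | CC[C@@H](C)C(=O)C1=C(O)[C@](CC=C)(C[C@H]2O[C@]2(C)CCC=C(C)C)C(=O)C(C)(C)C1=O
F2 | step 5 | (2S,3aS)-2-[(2R)-2-hydroxy-6-methylhept-5-en-2-yl]-5,5-dimethyl-7-[(2R)-2-methylbutanoyl]-3a-(prop-2-en-1-yl)-3,3a-dihydro-1-benzofuran-4,6(2H,5H)-dione | CC[C@@H](C)C(=O)C1=C2O[C@H]([C@](C)(O)CCC=C(C)C)C[C@]2(CC=C)C(=O)C(C)(C)C1=O
F3 | step 4 | (4R)-4-[(2E)-3,7-dimethylocta-2,6-dien-1-yl]-3-hydroxy-6,6-dimethyl-2-[(2R)-2-methylbutanoyl]-4-(prop-2-en-1-yl)cyclohex-2-ene-1,5-dione | CC[C@@H](C)C(=O)C1=C(O)[C@@](CC=C)(C/C=C(\C)CCC=C(C)C)C(=O)C(C)(C)C1=O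
F4 | step 1 | 3,5-dihydroxyphenyl (2R)-2-methylbutanoate | CC[C@@H](C)C(=O)Oc1cc(O)cc(O)c1
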